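**Retrosynthetic overview**

1. Numbering: pinane carbons C1–C7 as in spiro[bicyclo[3.1.1]heptane-2,2'-chromene] (C2 spiro, C6 = CMe2, C7 = CH2 bridge); chromene atoms are primed (O1', C3', C4', C4a', C5'–C8', C8a').
2. The target comes from its C4 ketone (oxygen removed last through the tosylhydrazone). That ketone is cut at C1–C2 and C5–C6 together, back to a spiro-fused 3-oxycyclobutanone with a prenyl group, so both pinane rings arise from one temporary four-membered ring.
3. Enabling feature: C2 belongs to both the dihydropyran and the pinane, is tertiary and bonded to O1', and can therefore be an oxocarbenium. C5 lies 1,4 to it through C3–C4 and is an enolate carbon once C4 is a carbonyl. C6 carries two methyls, so a C1=C6 prenyl alkene attacks through C1 and leaves a tertiary cation at C6 next to that enolate; C7 is the one-carbon tether.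
4. The cyclobutanone comes from a ketene [2+2] of prenylketene with the 2'-methylidene chromane-dione, made by Petasis methylenation of the enol lactone. The lactone comes from the lactol of an organocatalytic Michael addition of syncarpic acid to (E)-5-methylhex-2-enal, which sets C4'.
5. Ring order: dihydropyran (step 1), temporary spiro-cyclobutanone (step 5), then in step 6 the cyclohexane ring (C1–C2) followed by the cyclobutane (C5–C6).

Key step: step 6

Assumption (remark on the chemistry): 1, 2 and 6 are taken as catalogue chemicals; 1 is otherwise available by exhaustive C-methylation and deacetylation of 2',4',6'-trihydroxyacetophenone, and 2 by Wittig homologation of 3-methylbutanal.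

**Route**

Step 1
Reactants: 1 syncarpic acid (2,2,4,4-tetramethylcyclohexane-1,3,5-trione); 2 (E)-5-methylhex-2-enal
Product: 3 (4S)-2-hydroxy-4-(2-methylpropyl)-6,6,8,8-tetramethyl-3,4-dihydro-2H-chromene-5,7(6H,8H)-dione (lactol; both anomers)
Conditions: (R)-2-[diphenyl(trimethylsilyloxy)methyl]pyrrolidine (10 mol %), 2 (1.2 equiv), CH2Cl2, 0 °C → rt
Reagents that add atoms: none
Why: Organocatalytic Michael addition under iminium activation (diarylprolinol silyl ether catalysis): the enol carbon of 1 should add to the β-carbon of the (E,s-trans) iminium on the face away from the C(Ph)2OSiMe3 group, which with the (R)-catalyst gives the (S) centre at C4', and the adduct closes to the lactol.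

Step 2
Reactants: 3 lactol
Product: 4 (4S)-4-(2-methylpropyl)-6,6,8,8-tetramethyl-3,4-dihydro-2H-chromene-2,5,7(6H,8H)-trione (enol lactone)
Conditions: Ag2CO3 on Celite (3 equiv), toluene, 90 °C
Reagents that add atoms: none
Why: Fétizon oxidation of a lactol to the lactone on the silver carbonate surface under neutral conditions, which should leave the enol-derived ring oxygen and the C4' centre (not enolisable) untouched.

Step 3
Reactants: 4 enol lactone
Product: 5 (4S)-2-methylidene-4-(2-methylpropyl)-6,6,8,8-tetramethyl-3,4-dihydro-2H-chromene-5,7(6H,8H)-dione (exocyclic enol ether)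
Conditions: Cp2Ti(CH3)2 (1.5 equiv), toluene, 65 °C, dark; filtration through basic alumina
Reagents that add atoms: dimethyltitanocene, C[Ti](C)(C1C=CC=C1)C1C=CC=C1
Why: Petasis methylenation: the titanium methylidene formed by loss of methane should add to the unhindered, activated enol-lactone carbonyl and give the exocyclic enol ether under non-acidic conditions (no drift to the endocyclic isomer), while the C7' ketone between two quaternary carbons and the shielded vinylogous ester carbonyl should not compete.

Step 4
Reactants: 6 5-methylhex-4-enoic acid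
Product: 7 5-methylhex-4-enoyl chloride
Conditions: (COCl)2 (1.2 equiv), N,N-dimethylformamide (cat.), CH2Cl2, 0 °C → rt; volatiles removed
Reagents that add atoms: oxalyl chloride, ClC(=O)C(=O)Cl
Why: Acid chloride formation through the chloroiminium (Vilsmeier-type) intermediate; the trisubstituted alkene is inert under these conditions.

Step 5
Reactants: 5 exocyclic enol ether; 7 5-methylhex-4-enoyl chloride
Product: 9 (4S)-6,6,8,8-tetramethyl-2'-(3-methylbut-2-en-1-yl)-4-(2-methylpropyl)-3,4-dihydrospiro[chromene-2,1'-cyclobutane]-3',5,7(6H,8H)-trione (diastereomer mixture at the two new ring carbons), via prenylketene 8 (not isolated)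
Conditions: 7 (4 equiv) added over 8 h to 5 and iPr2NEt (5 equiv), MeCN, 60 °C
Reagents that add atoms: none
Why: Thermal ketene–enol ether [2+2] cycloaddition (Staudinger-type ketene cycloaddition): the nucleophilic CH2 terminus of 5 bonds to the ketene carbonyl carbon and the oxygen-bearing carbon to the prenyl-bearing carbon, which fixes the regiochemistry; the two new centres form unselectively, which is harmless because step 6 erases both.

Step 6
Reactants: 9 spirocyclobutanone
Product: 12 (1R,2S,4'S,5S)-6,6,6',6',8',8'-hexamethyl-4'-(2-methylpropyl)-3',4'-dihydrospiro[bicyclo[3.1.1]heptane-2,2'-chromene]-4,5',7'(6'H,8'H)-trione, via oxocarbenium–enolate zwitterion 10 (not isolated), via tertiary cation 11 (not isolated)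
Conditions: EtAlCl2 (1.1 equiv), CH2Cl2 (0.01 M), −78 → −30 °C; then H2O at −30 °C
Reagents that add atoms: none
Why: Proposed new method: EtAlCl2 on the cyclobutanone carbonyl should heterolyse the strained bond between the spiro carbon and the prenyl-bearing carbon (push from O1', pull from the carbonyl) to zwitterion 10, a tertiary oxocarbenium at C2 with an aluminium enolate at C4–C5; the closest known reaction type is the Lewis-acid formal [4+2] cycloaddition of 3-alkoxycyclobutanones with carbonyl compounds, allylsilanes and alkenes, and what is new is the one-carbon tether that makes the adduct bridged. The six-membered ring closes first by 6-exo Prins-type attack of C1 of the prenyl alkene on the oxocarbenium (Markovnikov, tertiary cation 11 at C6); only the enolate geometry with C3 and C7 cis can do this, and the other can return to 9 and re-open. The four-membered ring then closes by C-alkylation of the enolate carbon C5 with the neighbouring C6 cation across the 1,3-positions of the new cyclohexene (the reverse of the known acid cleavage of nopinone); O-alkylation would give a bridgehead enol ether, and proton loss is the competing exit that the aprotic, proton-scavenging Lewis acid at low temperature is meant to suppress. C2 should be set by attack anti to the isobutyl group at C4', which is held pseudoaxial by allylic strain with the C5' carbonyl. C1 should be set relative to C2 by an approach that places the cation-developing CMe2 terminus antiperiplanar to O1' and away from the C8' gem-dimethyl pair, so that O1' ends on the side of the CH2 bridge, while C5 is forced because the one-carbon bridge can only span cis. The step needs opening of the cyclobutanone in the presence of the more basic vinylogous ester carbonyl, which should follow from fast exchange of about one equivalent of Lewis acid, since only the cyclobutanone complex has an irreversible exit.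

Step 7
Reactants: 12 bicyclic ketone
Product: 13 (1R,2S,4'S,5S)-4-(4-methylbenzenesulfonylhydrazono) derivative of 12 (tosylhydrazone at C4; C=N geometry not defined)
Conditions: TsNHNH2 (1.3 equiv), EtOH, 50 °C
Reagents that add atoms: 4-methylbenzenesulfonohydrazide, Cc1ccc(cc1)S(=O)(=O)NN
Why: Condensation to the tosylhydrazone at the only unhindered, non-conjugated ketone; the near-neutral medium avoids enolisation towards C3, which would expel the β-oxygen O1' (E1cB).

Step 8
Reactants: 13 tosylhydrazone
Product: 16 (1R,2R,4'S,5S)-6,6,6',6',8',8'-hexamethyl-4'-(2-methylpropyl)-3',4'-dihydrospiro[bicyclo[3.1.1]heptane-2,2'-chromene]-5',7'(6'H,8'H)-dione (target CNP0231252.1), via N-borylated sulfonylhydrazine 14 (not isolated), via alkyldiazene 15 (not isolated)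
Conditions: catecholborane (2.5 equiv), CHCl3, 0 °C → rt; then NaOAc·3H2O (5 equiv), 60 °C
Reagents that add atoms: none
Why: Caglioti-type reductive deoxygenation (catecholborane variant): hydroboration of the C=N bond, acetate-induced loss of sulfinate to the alkyldiazene and loss of N2 should deliver the C4 methylene without an enolate, a carbocation or strong acid, so O1', the cyclobutane and all four stereocentres are kept.

**Compound list**

1 | syncarpic acid, 2,2,4,4-tetramethylcyclohexane-1,3,5-trione | CC1(C)C(=O)CC(=O)C(C)(C)C1=O | starting material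
2 | (E)-5-methylhex-2-enal | CC(C)C/C=C/C=O | starting material
3 | (4S)-2-hydroxy-4-(2-methylpropyl)-6,6,8,8-tetramethyl-3,4-dihydro-2H-chromene-5,7(6H,8H)-dione, lactol, both anomers | CC(C)C[C@H]1CC(O)OC2=C1C(=O)C(C)(C)C(=O)C2(C)C | intermediate
4 | (4S)-4-(2-methylpropyl)-6,6,8,8-tetramethyl-3,4-dihydro-2H-chromene-2,5,7(6H,8H)-trione, enol lactone | CC(C)C[C@H]1CC(=O)OC2=C1C(=O)C(C)(C)C(=O)C2(C)C | intermediate
5 | (4S)-2-methylidene-4-(2-methylpropyl)-6,6,8,8-tetramethyl-3,4-dihydro-2H-chromene-5,7(6H,8H)-dione, exocyclic enol ether | CC(C)C[C@H]1CC(=C)OC2=C1C(=O)C(C)(C)C(=O)C2(C)C | intermediate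
6 | 5-methylhex-4-enoic acid | CC(C)=CCCC(=O)O | starting material
7 | 5-methylhex-4-enoyl chloride | CC(C)=CCCC(=O)Cl | intermediate
8 | prenylketene, 5-methylhexa-1,4-dien-1-one | CC(C)=CCC=C=O | intermediate (not isolated)
9 | (4S)-6,6,8,8-tetramethyl-2'-(3-methylbut-2-en-1-yl)-4-(2-methylpropyl)-3,4-dihydrospiro[chromene-2,1'-cyclobutane]-3',5,7(6H,8H)-trione, mixture of diastereomers at the spiro carbon and at C2' | CC(C)C[C@H]1CC2(CC(=O)C2CC=C(C)C)OC3=C1C(=O)C(C)(C)C(=O)C3(C)C | intermediate
10 | ring-opened zwitterion: (4S)-4H-chromen-1-ium with the oxocarbenium at the future C2 and a dichloro(ethyl)aluminate enolate (O–C4=C5) carrying the prenyl group on C5 | CC(C)C[C@H]1CC(CC(O[Al-](CC)(Cl)Cl)=CCC=C(C)C)=[O+]C2=C1C(=O)C(C)(C)C(=O)C2(C)C | intermediate (not isolated)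
11 | monocyclic zwitterion after C1–C2 closure: spiro cyclohexenyl aluminate enolate with the 2-propyl cation (C6) on C1, configuration at C1, C2 and C4' as in the target | CC(C)C[C@H]1C[C@@]2(CC(O[Al-](CC)(Cl)Cl)=CC[C@@H]2[C+](C)C)OC3=C1C(=O)C(C)(C)C(=O)C3(C)C | intermediate (not isolated)
12 | (1R,2S,4'S,5S)-6,6,6',6',8',8'-hexamethyl-4'-(2-methylpropyl)-3',4'-dihydrospiro[bicyclo[3.1.1]heptane-2,2'-chromene]-4,5',7'(6'H,8'H)-trione, the target with C4=O and the same spatial arrangement (the C2 descriptor differs only through priorities) | CC(C)C[C@H]1C[C@@]2(CC(=O)[C@H]3C[C@@H]2C3(C)C)OC2=C1C(=O)C(C)(C)C(=O)C2(C)C | intermediate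
13 | tosylhydrazone of 12 at C4, (1R,2S,4'S,5S) | CC(C)C[C@H]1C[C@@]2(CC(=NNS(=O)(=O)c4ccc(C)cc4)[C@H]3C[C@@H]2C3(C)C)OC2=C1C(=O)C(C)(C)C(=O)C2(C)C | intermediate
14 | N-(1,3,2-benzodioxaborol-2-yl)-N'-tosylhydrazine at C4 (C4 configuration not defined) | CC(C)C[C@H]1C[C@@]2(CC(N(NS(=O)(=O)c4ccc(C)cc4)B5Oc6ccccc6O5)[C@H]3C[C@@H]2C3(C)C)OC2=C1C(=O)C(C)(C)C(=O)C2(C)C | intermediate (not isolated)
15 | alkyldiazene at C4 (C4 configuration not defined) | CC(C)C[C@H]1C[C@@]2(CC(N=N)[C@H]3C[C@@H]2C3(C)C)OC2=C1C(=O)C(C)(C)C(=O)C2(C)C | intermediate (not isolated)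
16 | (1R,2R,4'S,5S)-6,6,6',6',8',8'-hexamethyl-4'-(2-methylpropyl)-3',4'-dihydrospiro[bicyclo[3.1.1]heptane-2,2'-chromene]-5',7'(6'H,8'H)-dione, CNP0231252.1 | CC(C)C[C@H]1C[C@@]2(CC[C@H]3C[C@@H]2C3(C)C)OC2=C1C(=O)C(C)(C)C(=O)C2(C)C | target

**Step count and risks**

Total step count: 8. Longest linear sequence: 7 steps (steps 1, 2, 3, 5, 6, 7, 8; step 4 is a one-step side branch).

Steps most likely to fail:

1. Step 6 (Proposed new method). What may go wrong: proton loss from the zwitterion to an open-chain vinylogous ester instead of ring closure, elimination at the C6 cation before the cyclobutane closes, or attack on the wrong face of the oxocarbenium. Fallback (known chemistry, sets out from 1 and comes back at 16): 1 is condensed with 3-methylbutanal (piperidine, CH2Cl2, then dilute HCl; Knoevenagel condensation) to 2,2,4,4-tetramethyl-6-(3-methylbutylidene)cyclohexane-1,3,5-trione F1. This oxa-diene is heated with commercial (1S,5S)-(−)-β-pinene (toluene, 100 °C) in an inverse-electron-demand hetero-Diels–Alder reaction. The enone oxygen should bond to the disubstituted alkene carbon on the face away from the gem-dimethyl bridge, so the spiro centre and both bridgeheads come from the terpene, and 16 is separated from its C4' epimer by chromatography.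

2. Step 5. What may go wrong: ketene dimerisation outrunning the cycloaddition, because the enol ether oxygen is conjugated to the enone and only weakly donating, or base-induced isomerisation of the exocyclic enol ether to the endocyclic one. Fallback (sets out from 7 and 5, comes back at 9): 7 is converted with dimethylamine (Et3N, CH2Cl2, 0 °C) into N,N-dimethyl-5-methylhex-4-enamide F2. Tf2O and 2,6-di-tert-butyl-4-methylpyridine (CH2Cl2, −20 °C) turn F2 into the keteniminium salt N,N-dimethyl-(5-methylhexa-1,4-dienylidene)ammonium trifluoromethanesulfonate F3, a far stronger electrophile than the ketene. F3 adds to 5 in a keteniminium–alkene [2+2] cycloaddition to the spiro cyclobutaniminium trifluoromethanesulfonate F4, and hydrolysis with aqueous NaHCO3 gives 9.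

3. Step 8. What may go wrong: radical character during collapse of the alkyldiazene, which would open the cyclobutane next to C4, or over-reduction of another carbonyl by the borane. Fallback (sets out from 12, comes back at 16): 12 is converted with ethane-1,2-dithiol and Zn(OTf)2 (cat., CH2Cl2, 0 °C) into the C4 1,3-dithiolane of 12 F5, since only the unhindered ketone should react, and Raney nickel (EtOH, rt; Mozingo desulfurisation) takes F5 to 16.

**Further compounds**

F1 | step 6 | 2,2,4,4-tetramethyl-6-(3-methylbutylidene)cyclohexane-1,3,5-trione | CC(C)CC=C1C(=O)C(C)(C)C(=O)C(C)(C)C1=O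
F2 | step 5 | N,N-dimethyl-5-methylhex-4-enamide | CC(C)=CCCC(=O)N(C)C
F3 | step 5 | N,N-dimethyl-(5-methylhexa-1,4-dienylidene)ammonium trifluoromethanesulfonate | CC(C)=CCC=C=[N+](C)C.[O-]S(=O)(=O)C(F)(F)F
F4 | step 5 | spiro cyclobutaniminium trifluoromethanesulfonate (N,N-dimethyliminium analogue of 9, diastereomer mixture) | CC(C)C[C@H]1CC2(CC(=[N+](C)C)C2CC=C(C)C)OC3=C1C(=O)C(C)(C)C(=O)C3(C)C.[O-]S(=O)(=O)C(F)(F)F
F5 | step 8 | C4 1,3-dithiolane of 12 | CC(C)C[C@H]1C[C@@]2(CC3(SCCS3)[C@H]4C[C@@H]2C4(C)C)OC2=C1C(=O)C(C)(C)C(=O)C2(C)C
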